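**Strategy.** The pyranone ring (ring C) is disconnected between C-2 and C-3. Its O-1–CH2 unit is recognised as a former aryl methyl ether, and C-3, the stereocentre flanked by the C-4 ketone and ring B, as an aryl/acyl carbene. The precursor is therefore an open diaryl diazoketone whose ring A carries an ordinary methoxy group ortho to the ketone. One enantioselective dirhodium-catalysed C–H insertion into that O–CH3 group closes ring C, forms the C-2–C-3 bond and sets C-3. The ortho oxygen of ring B travels as a silyl ether, so that only the ring A methoxy group offers an O–C–H bond, and is methylated afterwards.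

Key step: step 8

Remark on the chemistry: the sense of induction of Rh2(PTAD)4 in this insertion cannot be predicted with certainty. The route uses the catalyst enantiomer found by a test reaction to give the (3S) product. Compounds 1, 2, 5 and 7 are taken as purchased.

Step 1
Reactants: 1 1-(2,4-dihydroxy-6-methoxyphenyl)ethanone; 2 1-bromo-3-methylbut-2-ene (prenyl bromide)
Product: 3 1-[2,4-dihydroxy-6-methoxy-3-(3-methylbut-2-en-1-yl)phenyl]ethanone
Conditions: 2 (1.0 equiv), 10% aq. KOH, 0 °C to rt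
Reagents that add atoms: none
Why: C-alkylation of the phenoxide in water (oxygen solvated, soft allylic electrophile) is the established entry to C-prenylated phloroacetophenones and should favour C-3, the carbon between the two hydroxyl-bearing carbons, over C-5 and over O-alkylation.

Step 2
Reactants: 3 1-[2,4-dihydroxy-6-methoxy-3-(3-methylbut-2-en-1-yl)phenyl]ethanone
Product: 4 1-[6-methoxy-3-(3-methylbut-2-en-1-yl)-2,4-bis(triisopropylsilyloxy)phenyl]ethanone
Conditions: iPr3SiOTf (2.4 equiv), 2,6-lutidine, CH2Cl2, −78 to 0 °C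
Reagents that add atoms: triisopropylsilyl trifluoromethanesulfonate, CC(C)[Si](OS(=O)(=O)C(F)(F)F)(C(C)C)C(C)C
Why: Silyl triflate silylation of phenols is fast enough to cap even the chelated, doubly flanked 2-OH, and the bulky triisopropylsilyl groups carry no O–C–H bond and resist migration to an enolate oxygen in the later base-mediated steps.

Step 3
Reactants: 5 2-iodobenzene-1,3-diol
Product: 6 4-bromo-2-iodobenzene-1,3-diol
Conditions: NBS (1.0 equiv), MeCN, −20 to 0 °C
Reagents that add atoms: N-bromosuccinimide, O=C1CCC(=O)N1Br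
Why: Electrophilic aromatic bromination goes to C-4, the only kind of free position that is ortho/para to both hydroxyl groups, and one equivalent of reagent at low temperature should hold it at mono-bromination.

Step 4
Reactants: 6 4-bromo-2-iodobenzene-1,3-diol; 7 (E)-4,4,5,5-tetramethyl-2-(3-methylbut-1-en-1-yl)-1,3,2-dioxaborolane
Product: 8 4-bromo-2-[(E)-3-methylbut-1-en-1-yl]benzene-1,3-diol
Conditions: Pd(PPh3)4 (5 mol%), K2CO3, 1,4-dioxane/H2O, 60 °C
Reagents that add atoms: none
Why: Suzuki–Miyaura coupling in which oxidative addition of zerovalent palladium to the C–I bond is much faster than to the C–Br bond, and the alkenyl boronate transfers with retention of its E geometry.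

Step 5
Reactants: 8 4-bromo-2-[(E)-3-methylbut-1-en-1-yl]benzene-1,3-diol
Product: 10 {4-bromo-2-[(E)-3-methylbut-1-en-1-yl]-3-(triethylsilyloxy)phenoxy}triisopropylsilane, via mono-triisopropylsilyl ether 9 (not isolated)
Conditions: iPr3SiCl (1.05 equiv), imidazole, DMF, 0 °C; then Et3SiCl (1.3 equiv), rt
Reagents that add atoms: triisopropylsilyl chloride, CC(C)[Si](Cl)(C(C)C)C(C)C; triethylsilyl chloride, CC[Si](Cl)(CC)CC
Why: Two phenol silylations in one flask, in which the bulky chloride takes the hydroxyl with only one ortho substituent and the small triethylsilyl chloride then caps the hydroxyl between bromine and the alkenyl group, the oxygen that must carry no O–C–H bond at the carbene stage and must later be freed selectively.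

Step 6
Reactants: 4 1-[6-methoxy-3-(3-methylbut-2-en-1-yl)-2,4-bis(triisopropylsilyloxy)phenyl]ethanone; 10 {4-bromo-2-[(E)-3-methylbut-1-en-1-yl]-3-(triethylsilyloxy)phenoxy}triisopropylsilane
Product: 11 1-[6-methoxy-3-(3-methylbut-2-en-1-yl)-2,4-bis(triisopropylsilyloxy)phenyl]-2-{3-[(E)-3-methylbut-1-en-1-yl]-2-(triethylsilyloxy)-4-(triisopropylsilyloxy)phenyl}ethanone
Conditions: Pd2(dba)3 (2 mol%), Xantphos (5 mol%), K3PO4, toluene, 80 °C
Reagents that add atoms: none
Why: Palladium-catalysed α-arylation of a methyl ketone enolate with an aryl bromide under mild phosphate base, where the hindered mono-arylated ketone should resist a second arylation.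

Step 7
Reactants: 11 1-[6-methoxy-3-(3-methylbut-2-en-1-yl)-2,4-bis(triisopropylsilyloxy)phenyl]-2-{3-[(E)-3-methylbut-1-en-1-yl]-2-(triethylsilyloxy)-4-(triisopropylsilyloxy)phenyl}ethanone
Product: 12 2-diazo-1-[6-methoxy-3-(3-methylbut-2-en-1-yl)-2,4-bis(triisopropylsilyloxy)phenyl]-2-{3-[(E)-3-methylbut-1-en-1-yl]-2-(triethylsilyloxy)-4-(triisopropylsilyloxy)phenyl}ethanone
Conditions: p-ABSA (1.3 equiv), DBU, MeCN, 0 °C to rt
Reagents that add atoms: 4-acetamidobenzenesulfonyl azide, CC(=O)Nc1ccc(cc1)S(=O)(=O)N=[N+]=[N-]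
Why: Regitz diazo transfer to the methylene that is activated by both the ketone and the aryl ring, the standard route from deoxybenzoins to α-aryl-α-diazoketones.

Step 8
Reactants: 12 2-diazo-1-[6-methoxy-3-(3-methylbut-2-en-1-yl)-2,4-bis(triisopropylsilyloxy)phenyl]-2-{3-[(E)-3-methylbut-1-en-1-yl]-2-(triethylsilyloxy)-4-(triisopropylsilyloxy)phenyl}ethanone
Product: 13 (3S)-3-{3-[(E)-3-methylbut-1-en-1-yl]-2-(triethylsilyloxy)-4-(triisopropylsilyloxy)phenyl}-6-(3-methylbut-2-en-1-yl)-5,7-bis(triisopropylsilyloxy)-2,3-dihydro-4H-chromen-4-one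
Conditions: Rh2(PTAD)4 (1 mol%; dirhodium tetrakis[(1-adamantyl)(N-phthalimido)acetate], enantiomer as required for the (3S) product), CH2Cl2, slow addition of 12 to 0.005 M, 25 °C
Reagents that add atoms: none
Why: Proposed new method: Rh2(PTAD)4 (divalent rhodium) expels N2 from 12 to give a rhodium-bound aryl/acyl carbene at C-3, which inserts through a concerted, hydride-transfer-like three-centre transition state into a C–H bond of the ring A methoxy group, whose oxygen lone pair stabilises the positive charge developing at the future C-2. The closest known reaction types are the dirhodium-catalysed C–H insertion of 2-alkoxyphenyl diazoketones to chroman-4-ones and the functionalisation of methyl ether C–H bonds by donor/acceptor rhodium carbenes; new is their combination in an α-aryl-α-diazoketone whose only stereocentre arises at the carbene carbon. Ring C closes by 1,6-C–H insertion through a six-membered cyclic transition state made of C-3, C-4, C-4a, C-8a, O-1 and C-2. The C-3 stereocentre is set under catalyst control, the chiral carboxylate pocket shielding one face of the carbene so that the C–H bond is delivered to the other, and it is formed directly as a C–H centre without a free enol. The step needs site selectivity for the ring A O–CH3 group: the ring B ortho oxygen (which as a methyl ether would undergo 1,5-insertion to a dihydrobenzofuran) and O-5 carry silyl groups without O–C–H bonds, the bulky triisopropylsilyl group on O-5 disfavours oxonium ylide formation, and the prenyl and styrenyl alkenes are meta-disposed and cannot be reached within the molecule. Slow addition at high dilution suppresses carbene dimerisation and intermolecular reaction with the trisubstituted and trans-disubstituted alkenes, which are poor partners for this bulky carbene.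

Step 9
Reactants: 13 (3S)-3-{3-[(E)-3-methylbut-1-en-1-yl]-2-(triethylsilyloxy)-4-(triisopropylsilyloxy)phenyl}-6-(3-methylbut-2-en-1-yl)-5,7-bis(triisopropylsilyloxy)-2,3-dihydro-4H-chromen-4-one
Product: 14 (3S)-3-{2-hydroxy-3-[(E)-3-methylbut-1-en-1-yl]-4-(triisopropylsilyloxy)phenyl}-6-(3-methylbut-2-en-1-yl)-5,7-bis(triisopropylsilyloxy)-2,3-dihydro-4H-chromen-4-one
Conditions: HF·pyridine, pyridine, THF, 0 °C
Reagents that add atoms: none
Why: Selective desilylation, since buffered acidic fluoride cleaves the small triethylsilyl ether far faster than the three triisopropylsilyl ethers and the non-basic medium leaves the enolisable C-3 stereocentre untouched.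

Step 10
Reactants: 14 (3S)-3-{2-hydroxy-3-[(E)-3-methylbut-1-en-1-yl]-4-(triisopropylsilyloxy)phenyl}-6-(3-methylbut-2-en-1-yl)-5,7-bis(triisopropylsilyloxy)-2,3-dihydro-4H-chromen-4-one
Product: 15 (3S)-3-{2-methoxy-3-[(E)-3-methylbut-1-en-1-yl]-4-(triisopropylsilyloxy)phenyl}-6-(3-methylbut-2-en-1-yl)-5,7-bis(triisopropylsilyloxy)-2,3-dihydro-4H-chromen-4-one
Conditions: CH2N2, Et2O/MeOH, 0 °C to rt
Reagents that add atoms: diazomethane, C=[N+]=[N-]
Why: O-methylation of the only free phenol with diazomethane proceeds by proton transfer and alkylation within the ion pair under neutral conditions, so no ketone enolate forms and C-3 keeps its configuration.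

Step 11
Reactants: 15 (3S)-3-{2-methoxy-3-[(E)-3-methylbut-1-en-1-yl]-4-(triisopropylsilyloxy)phenyl}-6-(3-methylbut-2-en-1-yl)-5,7-bis(triisopropylsilyloxy)-2,3-dihydro-4H-chromen-4-one
Product: 16 (3S)-5,7-dihydroxy-3-{4-hydroxy-2-methoxy-3-[(E)-3-methylbut-1-en-1-yl]phenyl}-6-(3-methylbut-2-en-1-yl)-2,3-dihydro-4H-chromen-4-one
Conditions: Bu4NF/AcOH (1:1, 4 equiv), THF, 0 °C to rt
Reagents that add atoms: none
Why: Global fluoride-mediated cleavage of the aryl silyl ethers, buffered with acetic acid so that no free phenoxide or other base can enolise the ketone and epimerise C-3.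

**Compound list**

1 | 1-(2,4-dihydroxy-6-methoxyphenyl)ethanone | CC(=O)c1c(O)cc(O)cc1OC | starting material
2 | 1-bromo-3-methylbut-2-ene | CC(C)=CCBr | starting material
3 | 1-[2,4-dihydroxy-6-methoxy-3-(3-methylbut-2-en-1-yl)phenyl]ethanone | CC(=O)c1c(O)c(CC=C(C)C)c(O)cc1OC | intermediate
4 | 1-[6-methoxy-3-(3-methylbut-2-en-1-yl)-2,4-bis(triisopropylsilyloxy)phenyl]ethanone | CC(=O)c1c(O[Si](C(C)C)(C(C)C)C(C)C)c(CC=C(C)C)c(O[Si](C(C)C)(C(C)C)C(C)C)cc1OC | intermediate
5 | 2-iodobenzene-1,3-diol | Oc1cccc(O)c1I | starting material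
6 | 4-bromo-2-iodobenzene-1,3-diol | Oc1ccc(Br)c(O)c1I | intermediate
7 | (E)-4,4,5,5-tetramethyl-2-(3-methylbut-1-en-1-yl)-1,3,2-dioxaborolane | CC(C)/C=C/B1OC(C)(C)C(C)(C)O1 | starting material
8 | 4-bromo-2-[(E)-3-methylbut-1-en-1-yl]benzene-1,3-diol | Oc1ccc(Br)c(O)c1/C=C/C(C)C | intermediate
9 | 6-bromo-2-[(E)-3-methylbut-1-en-1-yl]-3-(triisopropylsilyloxy)phenol | CC(C)[Si](Oc1ccc(Br)c(O)c1/C=C/C(C)C)(C(C)C)C(C)C | intermediate
10 | {4-bromo-2-[(E)-3-methylbut-1-en-1-yl]-3-(triethylsilyloxy)phenoxy}triisopropylsilane | CC[Si](CC)(CC)Oc1c(Br)ccc(O[Si](C(C)C)(C(C)C)C(C)C)c1/C=C/C(C)C | intermediate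
11 | 1-[6-methoxy-3-(3-methylbut-2-en-1-yl)-2,4-bis(triisopropylsilyloxy)phenyl]-2-{3-[(E)-3-methylbut-1-en-1-yl]-2-(triethylsilyloxy)-4-(triisopropylsilyloxy)phenyl}ethanone | COc1cc(O[Si](C(C)C)(C(C)C)C(C)C)c(CC=C(C)C)c(O[Si](C(C)C)(C(C)C)C(C)C)c1C(=O)Cc1ccc(O[Si](C(C)C)(C(C)C)C(C)C)c(/C=C/C(C)C)c1O[Si](CC)(CC)CC | intermediate
12 | 2-diazo-1-[6-methoxy-3-(3-methylbut-2-en-1-yl)-2,4-bis(triisopropylsilyloxy)phenyl]-2-{3-[(E)-3-methylbut-1-en-1-yl]-2-(triethylsilyloxy)-4-(triisopropylsilyloxy)phenyl}ethanone | COc1cc(O[Si](C(C)C)(C(C)C)C(C)C)c(CC=C(C)C)c(O[Si](C(C)C)(C(C)C)C(C)C)c1C(=O)C(=[N+]=[N-])c1ccc(O[Si](C(C)C)(C(C)C)C(C)C)c(/C=C/C(C)C)c1O[Si](CC)(CC)CC | intermediate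
13 | (3S)-3-{3-[(E)-3-methylbut-1-en-1-yl]-2-(triethylsilyloxy)-4-(triisopropylsilyloxy)phenyl}-6-(3-methylbut-2-en-1-yl)-5,7-bis(triisopropylsilyloxy)-2,3-dihydro-4H-chromen-4-one | CC[Si](CC)(CC)Oc1c([C@H]2COc3cc(O[Si](C(C)C)(C(C)C)C(C)C)c(CC=C(C)C)c(O[Si](C(C)C)(C(C)C)C(C)C)c3C2=O)ccc(O[Si](C(C)C)(C(C)C)C(C)C)c1/C=C/C(C)C | intermediate
14 | (3S)-3-{2-hydroxy-3-[(E)-3-methylbut-1-en-1-yl]-4-(triisopropylsilyloxy)phenyl}-6-(3-methylbut-2-en-1-yl)-5,7-bis(triisopropylsilyloxy)-2,3-dihydro-4H-chromen-4-one | Oc1c([C@H]2COc3cc(O[Si](C(C)C)(C(C)C)C(C)C)c(CC=C(C)C)c(O[Si](C(C)C)(C(C)C)C(C)C)c3C2=O)ccc(O[Si](C(C)C)(C(C)C)C(C)C)c1/C=C/C(C)C | intermediate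
15 | (3S)-3-{2-methoxy-3-[(E)-3-methylbut-1-en-1-yl]-4-(triisopropylsilyloxy)phenyl}-6-(3-methylbut-2-en-1-yl)-5,7-bis(triisopropylsilyloxy)-2,3-dihydro-4H-chromen-4-one | COc1c([C@H]2COc3cc(O[Si](C(C)C)(C(C)C)C(C)C)c(CC=C(C)C)c(O[Si](C(C)C)(C(C)C)C(C)C)c3C2=O)ccc(O[Si](C(C)C)(C(C)C)C(C)C)c1/C=C/C(C)C | intermediate
16 | (3S)-5,7-dihydroxy-3-{4-hydroxy-2-methoxy-3-[(E)-3-methylbut-1-en-1-yl]phenyl}-6-(3-methylbut-2-en-1-yl)-2,3-dihydro-4H-chromen-4-one | COc1c([C@H]2COc3cc(O)c(CC=C(C)C)c(O)c3C2=O)ccc(O)c1/C=C/C(C)C | target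

Total step count: 11. Longest linear sequence: 9 steps (from 5 through steps 3 to 11).

**Steps most likely to fail**

Step 8 (Proposed new method). The carbene may be diverted before it inserts: by oxonium ylide formation at the methoxy oxygen with rearrangement, by insertion into a Si–CH2 bond of the triethylsilyl group, or by dimerisation. It may also insert with poor facial selectivity, or by a stepwise path through a free enol that loses the stereochemical information. The fallback uses known chemistry, sets out from 11 and comes back at 13. Chelation-directed cleavage of the methyl ether ortho to the ketone with BCl3 (CH2Cl2, −78 °C) should give the 2-hydroxy deoxybenzoin F1. Heating F1 with N,N-dimethylformamide dimethyl acetal in toluene should give, through the enaminone F2 (not isolated), the protected isoflavone F3. Asymmetric transfer hydrogenation with RuCl(p-cymene)[(S,S)-TsDPEN] and HCO2H/Et3N (the mirror-image catalyst if the sense is opposite) should first reduce the C-2/C-3 double bond to 13 and its (3R) enantiomer F4. These interconvert by enolisation under the conditions while the catalyst reduces the ketone of the matched enantiomer (dynamic kinetic resolution), to give the cis-(3S,4S)-isoflavan-4-ol F5. Dess–Martin oxidation of the C-4 alcohol in CH2Cl2 at 0 °C returns 13.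

Step 6. Under hot basic enolate conditions the ortho silyl group may migrate to the enolate oxygen or a silyl ether may be lost, and the hindered enolate may couple sluggishly. The fallback sets out from 4 and 10 and comes back at 11. Soft enolisation of 4 with Me3SiOTf/Et3N (CH2Cl2, 0 °C) should give the trimethylsilyl enol ether F6. Bu3SnF then converts F6 in the flask into the tributyltin enolate F7 (not isolated), which is arylated by 10 under neutral conditions with PdCl2[P(o-tol)3]2 in toluene at reflux to give 11.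

Step 1. The alkylation may be poorly regioselective (C-5 against C-3), may go to oxygen, or may run on to bis-prenylation. The fallback sets out from 1 and comes back at 3. Selective O-alkylation of the non-chelated 4-OH with 3-chloro-3-methylbut-1-yne (CuCl2 cat., DBU, MeCN, 0 °C) should give the 1,1-dimethylpropargyl ether F8. Semi-hydrogenation (H2, Pd/CaCO3 poisoned with Pb(OAc)2, quinoline) should give the 1,1-dimethylallyl ether F9. Aromatic Claisen rearrangement of F9 (N,N-diethylaniline, 130 °C) delivers the normal prenyl group to C-3, the ortho position favoured by the bond fixation of the chelated ketone, and returns 3.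

Further compounds

F1 | step 8 | 1-[2-hydroxy-5-(3-methylbut-2-en-1-yl)-4,6-bis(triisopropylsilyloxy)phenyl]-2-{3-[(E)-3-methylbut-1-en-1-yl]-2-(triethylsilyloxy)-4-(triisopropylsilyloxy)phenyl}ethanone | Oc1cc(O[Si](C(C)C)(C(C)C)C(C)C)c(CC=C(C)C)c(O[Si](C(C)C)(C(C)C)C(C)C)c1C(=O)Cc1ccc(O[Si](C(C)C)(C(C)C)C(C)C)c(/C=C/C(C)C)c1O[Si](CC)(CC)CC
F2 | step 8 | 3-(dimethylamino)-1-[2-hydroxy-5-(3-methylbut-2-en-1-yl)-4,6-bis(triisopropylsilyloxy)phenyl]-2-{3-[(E)-3-methylbut-1-en-1-yl]-2-(triethylsilyloxy)-4-(triisopropylsilyloxy)phenyl}prop-2-en-1-one (enamine geometry not defined) | CN(C)C=C(C(=O)c1c(O)cc(O[Si](C(C)C)(C(C)C)C(C)C)c(CC=C(C)C)c1O[Si](C(C)C)(C(C)C)C(C)C)c1ccc(O[Si](C(C)C)(C(C)C)C(C)C)c(/C=C/C(C)C)c1O[Si](CC)(CC)CC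
F3 | step 8 | 3-{3-[(E)-3-methylbut-1-en-1-yl]-2-(triethylsilyloxy)-4-(triisopropylsilyloxy)phenyl}-6-(3-methylbut-2-en-1-yl)-5,7-bis(triisopropylsilyloxy)-4H-chromen-4-one | CC[Si](CC)(CC)Oc1c(-c2coc3cc(O[Si](C(C)C)(C(C)C)C(C)C)c(CC=C(C)C)c(O[Si](C(C)C)(C(C)C)C(C)C)c3c2=O)ccc(O[Si](C(C)C)(C(C)C)C(C)C)c1/C=C/C(C)C
F4 | step 8 | (3R)-3-{3-[(E)-3-methylbut-1-en-1-yl]-2-(triethylsilyloxy)-4-(triisopropylsilyloxy)phenyl}-6-(3-methylbut-2-en-1-yl)-5,7-bis(triisopropylsilyloxy)-2,3-dihydro-4H-chromen-4-one | CC[Si](CC)(CC)Oc1c([C@@H]2COc3cc(O[Si](C(C)C)(C(C)C)C(C)C)c(CC=C(C)C)c(O[Si](C(C)C)(C(C)C)C(C)C)c3C2=O)ccc(O[Si](C(C)C)(C(C)C)C(C)C)c1/C=C/C(C)C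
F5 | step 8 | (3S,4S)-3-{3-[(E)-3-methylbut-1-en-1-yl]-2-(triethylsilyloxy)-4-(triisopropylsilyloxy)phenyl}-6-(3-methylbut-2-en-1-yl)-5,7-bis(triisopropylsilyloxy)-3,4-dihydro-2H-chromen-4-ol | CC[Si](CC)(CC)Oc1c([C@H]2COc3cc(O[Si](C(C)C)(C(C)C)C(C)C)c(CC=C(C)C)c(O[Si](C(C)C)(C(C)C)C(C)C)c3[C@H]2O)ccc(O[Si](C(C)C)(C(C)C)C(C)C)c1/C=C/C(C)C
F6 | step 6 | {1-[6-methoxy-3-(3-methylbut-2-en-1-yl)-2,4-bis(triisopropylsilyloxy)phenyl]ethenyloxy}trimethylsilane | C=C(O[Si](C)(C)C)c1c(O[Si](C(C)C)(C(C)C)C(C)C)c(CC=C(C)C)c(O[Si](C(C)C)(C(C)C)C(C)C)cc1OC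
F7 | step 6 | tributyl{1-[6-methoxy-3-(3-methylbut-2-en-1-yl)-2,4-bis(triisopropylsilyloxy)phenyl]ethenyloxy}stannane | C=C(O[Sn](CCCC)(CCCC)CCCC)c1c(O[Si](C(C)C)(C(C)C)C(C)C)c(CC=C(C)C)c(O[Si](C(C)C)(C(C)C)C(C)C)cc1OC
F8 | step 1 | 1-{2-hydroxy-6-methoxy-4-[(2-methylbut-3-yn-2-yl)oxy]phenyl}ethanone | CC(=O)c1c(O)cc(OC(C)(C)C#C)cc1OC
F9 | step 1 | 1-{2-hydroxy-6-methoxy-4-[(2-methylbut-3-en-2-yl)oxy]phenyl}ethanone | CC(=O)c1c(O)cc(OC(C)(C)C=C)cc1OC
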